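I cannot tell the readings of eta, the flask asked about, from a flat line between 15.0 min and 90.0 min: complex with two exchanged averages 14.8% and starting complex 54.7%, each mean uncertain by 0.61 percentage points.

| flask | starting complex | incoming ligand | temperature | remark | time |
|---|---|---|---|---|---|
| eta | 0.47 M | 0.329 M | 25 °C | the very flask that is asked about, followed so far |  |
| delta | 0.23 M | 0.329 M | 31 °C | run made earlier |  |
| flask | 0.47 M | 0.329 M | 25 °C |  | 2.5 h |

| run | time / min | complex with two exchanged / % | starting complex / % |
|---|---|---|---|
| eta | 15.0 | 14 | 57 |
| eta | 30.0 | 15 | 53 |
| eta | 50.0 | 16 | 53 |
| eta | 60.0 | 15 | 56 |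
| eta | 80.0 | 16 | 55 |
| eta | 90.0 | 13 | 54 |
| delta | 0.200 | 6 | 70 |
| delta | 0.667 | 25 | 48 |
| delta | 1.00 | 34 | 42 |
| delta | 2.00 | 34 | 33 |
| delta | 2.50 | 35 | 31 |
| delta | 3.00 | 33 | 32 |

(scatter of a reading: 1.5 percentage points)

- Friday's: change nothing and wait 2.5 h more
- Thursday's: at 2.5 h take out 90% of the complex with two exchanged then present, then wait 2.5 h
- Wednesday's: at 2.5 h add incoming ligand, 100% of the amount charged, then wait 2.5 h
- Sunday's: at 2.5 h raise the temperature by 10 K, then wait 2.5 h

1. complex with two exchanged, in percent of the starting complex first charged, at 2.5 h
2. which option adds most complex with two exchanged ("none" when 2 percentage points or less is all one gets) (Friday's / Thursday's / Wednesday's / Sunday's / none)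
3. complex with two exchanged present, with what was taken out counted in, in percent of the starting complex first charged, after Friday's
4. complex with two exchanged present, with what was taken out counted in, in percent of the starting complex first charged, after Thursday's

- complex with two exchanged that was removed still counts
- additions bring no volume worth counting

So I replace the curve by its mean: 14.8% at 2.5 h, and nothing added by Friday's. I take the remaining 30.5% as complex with one exchanged, which makes 0.283 M of leaving ligand and leaves 0.0462 M of incoming ligand free, so I read the flat line as an equilibrium. Incoming ligand is the limiting reagent, with 0.329 M against the 0.940 M that two exchanges on the whole charge take.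

These amounts give 3.19, my exchange constant: the square root of complex with two exchanged over starting complex, times leaving ligand over free incoming ligand. Taking both steps alike, the ratio s of each product to its predecessor is this constant times free incoming ligand over leaving ligand. A flask then needs, in equivalents of incoming ligand, its mean exchanges per complex times one plus s over the constant.

At s equal to one, the three forms of the complex stand equal and that need is 1.31. Wednesday's brings 1.40 equivalents, so I reckon complex with two exchanged at about a third of the charge, a gain near 18 points.

The forecast says 15% now, 15% after Friday's, 21% after Thursday's and Wednesday's as best, on the ground that “The plateaus show equilibrium rather than slow reaction”.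

The flask gives 14.4% now, 14.4% after Friday's and 20.1% after Thursday's, and Wednesday's is best, gaining 19 points against 5.7 points for Thursday's and 1.7 points for Sunday's.

    starting complex + incoming ligand ⇌ leaving ligand + complex with one exchanged (K = 3.20, k = 3.59 /M/min, Ea = 66.0 kJ/mol, ΔH = −33.0 kJ/mol)
    complex with one exchanged + incoming ligand ⇌ leaving ligand + complex with two exchanged (K = 2.67, k = 7.13 /M/min, Ea = 62.0 kJ/mol, ΔH = 8.00 kJ/mol)
    (constants at 25 °C)

With the other charges held, the answer to "now" has moved by 5 points at 0.375 M of starting complex. A neighbouring flask lies below that, with 0.19 M of starting complex and 1.73 equiv of incoming ligand. For it I try s of 1.40, which needs 1.76 equivalents, close to its charge, and puts complex with two exchanged at 45.0%. That neighbour holds 42.1%.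

(The readings stem from a simulated flask with constants of no real substance; scatter was added.)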